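The 31-membered lactone ring (C1–C30 plus the ring oxygen) carries no function other than the C1 ester, so any CH2–CH2 bond can be hidden as an alkene. The route cuts C10–C11, two plain mid-chain methylenes, because this splits the chain into a C10 piece from an undec-10-enoyl unit and a C20 piece from icosanedioic acid. The precursor is the open-chain ester dialdehyde 20-oxoicosyl 10-oxodecanoate, whose formyl carbons are C10 and C11. A titanium-mediated reductive carbonyl coupling joins them, expels both oxygens and closes the macrocycle in a single operation. Hydrogenation then erases the alkene.

Key step: step 5

Numbering and atom count: lactone numbering is used, with C1 the carbonyl carbon and C30 the OCH2 carbon. The target is C1 plus 29 CH2 plus one ring oxygen (31 ring members, C30H58O2, no stereocentre). The halves contribute 10 and 20 carbons.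

Assumption: alkene 9 should form as an E/Z mixture and is drawn E. Both geometries converge on 10 in step 6.

Design remark: the alcohol is oxidised before the alkene is cleaved, so no hydroxy aldehyde is ever present. The dialdehyde is freed of phosphine oxide by chromatography and used fresh, because oxygen donors consume low-valent titanium.

Step 1
Reactants: 1 icosanedioic acid
Product: 2 icosane-1,20-diol
Conditions: BH3·SMe2 (5 equiv), THF, 0 °C → 50 °C; MeOH quench
Reagents that add atoms: none
Why: Borane reduction of carboxylic acids runs through soluble acyloxyboranes, so both carboxyl groups of the sparingly soluble diacid should reach CH2OH without the insoluble carboxylate salts that slow aluminium hydride reductions.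

Step 2
Reactants: 2 icosane-1,20-diol (3 equiv); 3 undec-10-enoyl chloride (1 equiv)
Product: 4 20-hydroxyicosyl undec-10-enoate
Conditions: pyridine, DMAP (cat.), THF, 50 °C, slow addition of 3; excess 2 crystallised out on cooling and recycled
Reagents that add atoms: none
Why: This is a nucleophilic acyl substitution (O-acylation) under statistical control, in which the threefold excess of warm, dissolved diol and the slow feed of acid chloride should make the monoester the main acylation product.

Step 3
Reactants: 4 20-hydroxyicosyl undec-10-enoate
Product: 5 20-oxoicosyl undec-10-enoate
Conditions: Dess–Martin periodinane (1.2 equiv), CH2Cl2, 0 °C → rt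
Reagents that add atoms: none
Why: The Dess–Martin oxidation stops at the aldehyde and leaves the terminal alkene and the ester untouched, and placing it before the alkene cleavage removes the risk of hemiacetal oxidation to oligomeric esters.

Step 4
Reactants: 5 20-oxoicosyl undec-10-enoate
Product: 7 20-oxoicosyl 10-oxodecanoate, via secondary ozonide 6 (not isolated)
Conditions: O3/O2, CH2Cl2, −78 °C, Sudan red 7B as end-point indicator; N2 purge; PPh3 (1.2 equiv), −78 °C → rt; flash chromatography, used at once
Reagents that add atoms: ozone, [O-][O+]=O
Why: Ozonolysis by the Criegee mechanism followed by phosphine reduction removes the terminal CH2 and leaves C10 as the second formyl group, since the alkene reacts with ozone at −78 °C far faster than an aldehyde C–H and the dye prevents an excess of ozone.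

Step 5
Reactants: 7 20-oxoicosyl 10-oxodecanoate
Product: 9 (E)-triacont-10-en-30-olide (with its Z isomer), via titanium pinacolate 8 (not isolated)
Conditions: TiCl3(DME)1.5 (15 equiv), Zn–Cu couple (45 equiv), DME, reflux, 4 h; then 7 in DME by syringe pump over 36 h (final about 2 mM); reflux 3 h more; cool, filter through a silica pad
Reagents that add atoms: none
Why: The Zn–Cu couple reduces the trivalent titanium chloride to a low-valent titanium slurry that passes one electron to each formyl group; the two surface-held ketyl radicals combine at carbon to the pinacolate 8, and at reflux both C–O bonds break in favour of strong Ti–O bonds to release the C10=C11 alkene. The closest known reaction type is the intramolecular McMurry coupling of long-chain dialdehydes to large cycloalkenes. The 31-membered ring is closed end to end by union of the two chain termini, both new sp2 carbons being endocyclic, and the anchoring of both ends on titanium before bond formation should make the closure largely insensitive to ring size. No lasting stereocentre is created, the two carbinol centres of 8 vanish on deoxygenation, and the uncontrolled alkene geometry is erased in step 6. The step needs formyl–formyl coupling ahead of formyl–ester and intermolecular coupling: aldehydes accept an electron far more readily than an ester, the ester could only give a strained 10-membered carbocycle with C10 or a 22-membered enol ether with C11, and slow addition into a large excess of reagent keeps free 7 at very low concentration. The heating time after the addition is kept short to spare the ester.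

Step 6
Reactants: 9 (E)-triacont-10-en-30-olide (with its Z isomer)
Product: 10 triacontan-30-olide (oxacyclohentriacontan-2-one)
Conditions: H2 (1 atm), 10% Pd/C, EtOAc/THF, rt
Reagents that add atoms: none
Why: Heterogeneous catalytic hydrogenation saturates an unhindered 1,2-disubstituted alkene of either geometry, while the lactone is inert to H2 over Pd/C.

Compound list

1 | icosanedioic acid | OC(=O)CCCCCCCCCCCCCCCCCCC(=O)O | starting material
2 | icosane-1,20-diol | OCCCCCCCCCCCCCCCCCCCCO | intermediate
3 | undec-10-enoyl chloride | C=CCCCCCCCCC(=O)Cl | starting material
4 | 20-hydroxyicosyl undec-10-enoate | C=CCCCCCCCCC(=O)OCCCCCCCCCCCCCCCCCCCCO | intermediate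
5 | 20-oxoicosyl undec-10-enoate | C=CCCCCCCCCC(=O)OCCCCCCCCCCCCCCCCCCCC=O | intermediate
6 | 20-oxoicosyl 9-(1,2,4-trioxolan-3-yl)nonanoate (secondary ozonide, not isolated) | C1OOC(CCCCCCCCC(=O)OCCCCCCCCCCCCCCCCCCCC=O)O1 | intermediate
7 | 20-oxoicosyl 10-oxodecanoate (ester dialdehyde, precursor of the key step) | O=CCCCCCCCCC(=O)OCCCCCCCCCCCCCCCCCCCC=O | intermediate
8 | titanium pinacolate at C10/C11 of the closed ring, idealised as the monomeric divalent titanium 1,2-diolate, both relative configurations (not isolated) | O=C1CCCCCCCCC2O[Ti]OC2CCCCCCCCCCCCCCCCCCCO1 | intermediate
9 | (E)-triacont-10-en-30-olide, (11E)-oxacyclohentriacont-11-en-2-one, expected together with the Z isomer | O=C1CCCCCCCC/C=C/CCCCCCCCCCCCCCCCCCCO1 | intermediate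
10 | triacontan-30-olide (oxacyclohentriacontan-2-one) | O=C1CCCCCCCCCCCCCCCCCCCCCCCCCCCCCO1 | target

Total step count: 6. Longest linear sequence: 6 steps (1 → 2 → 4 → 5 → 7 → 9 → 10).

Steps most likely to fail

Step 5 carries the main risk.
- What may go wrong: electron transfer to the in-chain ester with formyl–ester coupling or C–O cleavage, intermolecular coupling to dimers and oligomers, or stalling at the pinacolate stage.
- The fallback replaces reductive carbonyl coupling by olefin metathesis. It sets out from 5 and returns at 9.
- The aldehyde of 5 is methylenated chemoselectively with methylidenetriphenylphosphorane F1 (from Ph3PCH3Br and KOtBu, THF, 0 °C) to give henicos-20-en-1-yl undec-10-enoate F2.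
- Ring-closing metathesis of F2 uses the second-generation Grubbs catalyst, (H2IMes)(PCy3)Cl2Ru=CHPh, in dilute refluxing CH2Cl2, with 1,4-benzoquinone added to suppress alkene migration.
- This should form the same C10=C11 bond. The detour replaces steps 4 and 5 without adding a step.

Step 2 is the second risk.
- What may go wrong: over-acylation to the diester, and sluggish heterogeneous reaction because the diol dissolves poorly.
- The fallback forms the ester C–O bond by carboxylate alkylation instead of alcohol acylation. It sets out from 2 and returns at 4.
- Monobromination of 2 with 48% aqueous HBr in refluxing toluene is a known selective desymmetrisation of long α,ω-diols and gives 20-bromoicosan-1-ol F3.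
- The primary bromide of F3 is then displaced in an SN2 reaction by potassium undec-10-enoate F4 (from commercial undec-10-enoic acid and K2CO3) in DMF at 60 °C. The free hydroxyl should stay passive under these conditions.

Step 4 is the third risk.
- What may go wrong: over-oxidation of the resident formyl group by ozone, or trapping of the carbonyl oxide by that aldehyde to give cross-ozonides that are reduced slowly.
- The fallback keeps every aldehyde away from ozone. It sets out from 4 and returns at 7.
- Ozonolysis of 4 in CH2Cl2 at −78 °C gives 20-hydroxyicosyl 9-(1,2,4-trioxolan-3-yl)nonanoate F5.
- F5 is reduced in the same flask with NaBH4/MeOH at 0 °C to 20-hydroxyicosyl 10-hydroxydecanoate F6, a storable diol.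
- A twofold Dess–Martin oxidation of F6 then creates both formyl groups at once, immediately before the coupling. The detour replaces steps 3 and 4 without adding a step.

Further compounds

F1 | step 5 | methylidenetriphenylphosphorane | C=P(c1ccccc1)(c1ccccc1)c1ccccc1
F2 | step 5 | henicos-20-en-1-yl undec-10-enoate | C=CCCCCCCCCC(=O)OCCCCCCCCCCCCCCCCCCCC=C
F3 | step 2 | 20-bromoicosan-1-ol | OCCCCCCCCCCCCCCCCCCCCBr
F4 | step 2 | potassium undec-10-enoate | C=CCCCCCCCCC(=O)[O-].[K+]
F5 | step 4 | 20-hydroxyicosyl 9-(1,2,4-trioxolan-3-yl)nonanoate | C1OOC(CCCCCCCCC(=O)OCCCCCCCCCCCCCCCCCCCCO)O1
F6 | step 4 | 20-hydroxyicosyl 10-hydroxydecanoate | OCCCCCCCCCC(=O)OCCCCCCCCCCCCCCCCCCCCO
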